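The pitfall I watched for was reading a high early yield as something a flask keeps: the dawn run stood at 63.4% after 2.00 min but at 12.8% after 12.0 min.

| flask | starting material | partner | reagent | temperature | remark | time |
|---|---|---|---|---|---|---|
| dawn | 0.20 M | 0.40 M | 0.50 M | 25 °C | run made earlier |  |
| midnight | 0.13 M | 0.40 M | 0.50 M | 40 °C | run made earlier |  |
| autumn | 0.30 M | 0.40 M | 0.50 M | 25 °C | run made earlier |  |
| maple | 0.20 M | 0.400 M | 0.500 M | 40 °C | everything together at the start | 6.0 min |
| alder | 0.20 M (fed, over 5.0 min) | 0.400 M | 0.500 M |  | the addition at 10 °C, then warmed to 40 °C; the feed brings no volume worth counting | 6.0 min |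
| elm | 0.20 M | 0.400 M | 0.500 M (fed, over 5.0 min) | 40 °C | all else is in the flask from the start; the feed brings no volume worth counting | 6.0 min |
| birch | 0.20 M (fed, over 5.0 min) | 0.400 M | 0.500 M | 40 °C | all else is in the flask from the start; the feed brings no volume worth counting | 6.0 min |

| run | time / min | target / % |
|---|---|---|
| dawn | 1.00 | 50.1 |
| dawn | 2.00 | 63.4 |
| dawn | 3.00 | 60.5 |
| dawn | 4.00 | 52.3 |
| dawn | 8.00 | 26.4 |
| dawn | 12.0 | 12.8 |
| midnight | 0.500 | 56.7 |
| midnight | 1.33 | 30.4 |
| midnight | 2.50 | 8.0 |
| midnight | 4.00 | 2.4 |
| midnight | 6.00 | 0.3 |
| midnight | 8.00 | 0 |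
| autumn | 1.00 | 36.0 |
| autumn | 2.00 | 43.7 |
| autumn | 3.00 | 43.3 |
| autumn | 5.00 | 34.9 |
| autumn | 8.00 | 22.7 |
| autumn | 15.0 | 7.8 |

(scatter of a reading: 0.5 percentage points)

- the earlier runs were read with a standard deviation of 0.5 percentage points

* which flask leads in amount of target, in percent of the starting material charged ("all alike" within 1.5 percentage points) (maple / alder / elm / birch / all alike)
* how much target is there at the end, in percent of the starting material charged: maple
* how much target is there at the end, in percent of the starting material charged: alder
* how much target is there at the end, in percent of the starting material charged: elm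
* how much target is there at the end, in percent of the starting material charged: birch

So I looked at the rate of loss alone. Late in the runs at 25 °C, the slope of ln(target) against time gave 0.181 min⁻¹ in the dawn run, charged at 0.20 M, and 0.153 min⁻¹ in the autumn run, charged at 0.30 M. The constant had not risen with the charge, so I took the target's own concentration as the one that set the order, a first-order loss. From the midnight run I read the loss constant k of the target at 40 °C, the slope of ln(target) against time:

k = ln(30.4 / 2.4) / (4.00 min − 1.33 min) = 0.951 min⁻¹

The rate of loss therefore halved with the target every 0.729 min, and a hold of time τ with no new target left the fraction exp(−kτ). That gave me two factors: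

alder, warm stretch after the feed: exp(−k·1.00 min) = 38.6%

maple, whole time: exp(−k·6.0 min) = 0.333%

I expected alder to lead, since its factor was far larger than maple's, and I held that alder's reading would be this factor times whatever target stood at the end of the cold feed, plus what formed afterwards.

The forecast named alder as the leader, with 0.4% for maple, 40% for alder, 3% for elm and 9.5% for birch, on the ground that in alder the “target sits safely at 10 °C and sees only one minute at 40 °C”.

    starting material + open intermediate → side product (k = 0.0890 M⁻¹ s⁻¹, Ea = 68.0 kJ mol⁻¹)
    open intermediate + second intermediate → target (k = 0.620 M⁻¹ s⁻¹, Ea = 51.0 kJ mol⁻¹)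
    starting material + reagent → open intermediate (k = 0.610 M⁻¹ s⁻¹, Ea = 43.0 kJ mol⁻¹)
    reagent + partner → second intermediate (k = 0.120 M⁻¹ s⁻¹, Ea = 43.0 kJ mol⁻¹)
    2 open intermediate → homo product (k = 0.0160 M⁻¹ s⁻¹, Ea = 50.0 kJ mol⁻¹)
    target → over-reaction product (k = 0.0190 s⁻¹, Ea = 95.0 kJ mol⁻¹)
    (constants at 40 °C)

The flask gave alder the lead at 30.6%, with maple at 0.171%, elm at 2.18% and birch at 1.74%. At the end of the feed, alder held 53.0% target beside 28.2% starting material. My factor, read from the midnight run, applied to that target gives the estimate 20.5%, and the flask stood 10 points above this estimate.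

On the neighbour, alder left until 10 min, k carried from the reading at 6.0 min gives 0.682%. The computed flask holds 0.474%.

The runs come from a simulation with constants of no real substance.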